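In a one-step world J would take up two E, give Q and stop, and Q would stay. But in the beta run Q falls from 42.8 % to 16.4 %, and X falls with it. So Q and X form a pool, exchanging by Q + E ⇌ X + G, and the pool leaks through X.

| setting | gamma | beta | alpha | flask |
|---|---|---|---|---|
| J | 0.015 M | 0.015 M | 0.015 M | 0.015 M |
| E | 0.022 M | 0.090 M | 0.045 M | 0.0450 M |
| G | 0.030 M | 0.030 M | 0.015 M | 0.0300 M |
| remark | run made earlier | run made earlier | run made earlier |  |
| time |  |  |  | 10 h |

- gamma (time / h: Q / %, X / %): 0.667: 53.5, 3.0; 2.00: 63.9, 0.5; 4.00: 65.6, 0; 6.00: 65.9, 0.2; 8.00: 65.3, 0.6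
- beta (time / h: Q / %, X / %): 1.50: 42.8, 36.6; 3.00: 33.3, 28.3; 5.00: 24.6, 20.0; 6.00: 21.0, 16.7; 8.00: 16.4, 12.0
- alpha (time / h: Q / %, X / %): 0.667: 70.0, 20.5; 1.33: 72.3, 18.3; 2.50: 68.1, 15.8; 4.00: 62.8, 13.2; 8.00: 51.9, 8.9

(scatter of a reading: 0.3 percentage points)

* equivalents of E to J, everything else as given, that leave most Q at 10 h
* the amount of Q then, in percent of the J charged
* the amount of Q with the amounts as given

Here is my reckoning, with J counted as converted and whatever X decays into counted as holding E as X does. The first beta reading gives K = cX·cG/(cQ·cE) = 1.14. The pool's fall over the beta run, divided by X's mean share, gives k = 0.358 h⁻¹.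

The flask has 3.00 equivalents of E, so in units of the J charged cE = cQ and cG = 5 − cQ. Q therefore starts at 81.8 % of the pool. The drain, k times X's share of the pool, is the fraction of the pool lost per hour: 0.0653 h⁻¹ at the start. With cE = cQ and cG taken as nearly steady, the leak goes as cQ squared, which is second order, so the drain sinks with the pool. My reckoning then puts the pool at 60.5 % at the asked time, and Q at 53.3 %.

The forecast says 52.5 %, and 91.5 % at 2.08 equiv, where “the best charge just consumes J and leaves no free E”.

The flask gives 52.3 %, and 90.4 % at 2.04 equiv.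

    J + E → G + Z (k = 4.40 M⁻¹ min⁻¹)
    Z + E → G + Q (k = 12.0 M⁻¹ min⁻¹)
    Q + E ⇌ G + X (K = 1.20, k = 1.90 M⁻¹ min⁻¹)
    X → L (k = 0.00600 min⁻¹)

In the flask, k times X's simulated share makes the drain 0.0424 h⁻¹ at 10.0 h, down from my reckoned 0.0653 h⁻¹ at the start. The neighbouring flask has 0.076 M of E, its other charges and time as in the flask, and 44 % of that E is left at the end. So I hold cE/cG fixed at its value with Q at 33.3 %, which is the pseudo-first-order case. That gives cX/cQ = 0.587 and a steady drain of 0.132 h⁻¹, higher than the flask's start. Taken as steady, that drain makes the pool decay exponentially, which puts Q at 16.8 %. The neighbouring flask holds 17.2 % of Q at 10.0 h.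

The earlier runs and the new flask were computed on assumed constants; noise was put on by code.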